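**Assumptions (one line each)**
- The Rh/BINAP ligand antipode is chosen to give the (R)-ketone 6.
- Enolate alkylations of 8 and 9 occur anti to the C5 isopropenyl group.
- Atom labels use atisane numbering (C1–C20). C9 carries the lactone oxygen, and C16(=CH2)–C15(=O) is the exomethylene ketone bridge.

## Retrosynthetic overview
1. Crotobarin ⇐ Wittig methylenation of C16 in a C15/C16 α-dione, with C14-OAc from a C14 ketone (enol-ether hydrolysis, then equilibrating reduction and acetylation).
2. The core (ring B, the bicyclo[2.2.2]octane, the O-bearing quaternary C9 and the C8/C9/C10 contiguous quaternary centres) ⇐ one oxidative dearomatization/IMDA of a 3-methoxy masked o-benzoquinone with a tethered exocyclic enol δ-lactone. Ring order: the lactone ring forms first; then ring B and the bicycle form together in the IMDA.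
3. Enol lactone ⇐ 6-exo-dig cycloisomerization of an alkynoic acid. That acid ⇐ Eschenmoser–Tanabe fragmentation of a 6,6-disubstituted 5-isopropenylcyclohexenone epoxide. C5 comes from Rh-catalysed asymmetric 1,4-addition, and C10 from anti-selective sequential alkylations.
4. The arene tether ⇐ Negishi coupling of an alkylzinc with a MOM-protected bromo-dimethoxyphenol made from 2,5-dimethoxyphenol.

## Route

**Step 1**
Reactants: 1 2,5-dimethoxyphenol
Product: 2 1-(methoxymethoxy)-2,5-dimethoxybenzene
Conditions: MOMCl, i-Pr2NEt, CH2Cl2, 0 °C → rt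
Reagents that add atoms: chloromethyl methyl ether (ClCOC)
Why: Williamson-type O-protection as MOM ether, which is needed as a directing group for the next lithiation.

**Step 2**
Reactants: 2
Product: 3 2-bromo-1,4-dimethoxy-3-(methoxymethoxy)benzene
Conditions: n-BuLi, THF, −78 → 0 °C; then BrCCl2CCl2Br, −78 °C → rt
Reagents that add atoms: 1,2-dibromo-1,1,2,2-tetrachloroethane (BrC(Cl)(Cl)C(Cl)(Cl)Br)
Why: Directed ortho-metalation occurs at the position flanked by OMOM and OMe (cooperative directing effect), then Br quench.

**Step 3**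
Reactants: 4 cyclohex-2-en-1-one; 5 prop-1-en-2-ylboronic acid
Product: 6 (R)-3-(prop-1-en-2-yl)cyclohexan-1-one
Conditions: [Rh(cod)Cl]2 (1.5 mol %), (R)-BINAP (3 mol %), aq. KOH, dioxane/H2O, 50 °C
Reagents that add atoms: none
Why: Rh-catalysed asymmetric conjugate addition of an alkenylboronic acid, which sets the C5 stereocentre through the chiral ligand.

**Step 4**
Reactants: 6
Product: 7 TMS enol ether (C1–C6 enol) of 6
Conditions: LDA, TMSCl, THF, −78 °C
Reagents that add atoms: chlorotrimethylsilane (C[Si](C)(C)Cl)
Why: Kinetic deprotonation at the less hindered α'-position (C6, remote from the C3 branch) and silyl trapping.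

**Step 5**
Reactants: 7
Product: 8 (R)-5-(prop-1-en-2-yl)cyclohex-2-en-1-one
Conditions: Pd(OAc)2 (10 mol %), benzoquinone, MeCN, rt
Reagents that add atoms: none
Why: Saegusa–Ito oxidation gives the enone without touching the stereocentre or the isopropenyl group.

**Step 6**
Reactants: 8
Product: 9 (5R,6S)-6-methyl-5-(prop-1-en-2-yl)cyclohex-2-en-1-one
Conditions: LDA, THF, −78 °C; then MeI
Reagents that add atoms: iodomethane (CI)
Why: Kinetic α'-alkylation of the enolate by axial attack anti to the C5 isopropenyl group, giving the trans-6-methyl ketone.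

**Step 7**
Reactants: 9; 10 tert-butyl(3-iodopropoxy)dimethylsilane
Product: 11 (5S,6S)-6-methyl-6-[3-(TBSO)propyl]-5-(prop-1-en-2-yl)cyclohex-2-en-1-one
Conditions: LDA, THF, −78 °C; then 10, DMPU, −78 → −20 °C
Reagents that add atoms: none
Why: Second α'-alkylation through the trisubstituted enolate, again anti to isopropenyl. This sets the quaternary C10 with Me cis and the chain trans to isopropenyl, as in the target.

**Step 8**
Reactants: 11
Product: 12 2,3-epoxy ketone of 11 (epoxide stereochemistry irrelevant, destroyed in step 9)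
Conditions: 30% H2O2, aq. NaOH, MeOH, 0 °C
Reagents that add atoms: hydrogen peroxide (OO)
Why: Weitz–Scheffer nucleophilic epoxidation is selective for the enone over the isopropenyl alkene.

**Step 9**
Reactants: 12
Product: 13 alkynyl aldehyde OHC–CH2–CH(isopropenyl)–C(Me)(CH2CH2CH2OTBS)–C≡CH
Conditions: TsNHNH2, AcOH (cat.), CH2Cl2, 0 °C → rt
Reagents that add atoms: none
Why: Eschenmoser–Tanabe fragmentation cleaves the ring and makes the terminal alkyne (C9≡C11) and the C7 aldehyde, with C5 and C10 untouched.

**Step 10**
Reactants: 13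
Product: 14 primary alcohol (C7–OH)
Conditions: NaBH4, MeOH, 0 °C
Reagents that add atoms: none
Why: Chemoselective aldehyde reduction; the alkyne, silyl ether and isopropenyl group are inert.

**Step 11**
Reactants: 14
Product: 15 primary iodide (C7–I)
Conditions: I2, PPh3, imidazole, CH2Cl2, 0 °C
Reagents that add atoms: iodine (II)
Why: Appel-type (Garegg–Samuelsson) iodination proceeds at the primary carbon without stereochemical consequence.

**Step 12**
Reactants: 15; 3
Product: 16 aryl-tethered alkyne (Ar–C7H2–C6H2–C5…, MOM aryl ether, OTBS, terminal alkyne)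
Conditions: (i) Zn dust, LiCl, TMSCl/BrCH2CH2Br (cat.), THF, 40 °C; (ii) 3, Pd-PEPPSI-IPent (3 mol %), THF/NMP, 25 °C
Reagents that add atoms: none
Why: Negishi cross-coupling of a primary alkylzinc with the di-ortho-substituted aryl bromide forms the C7–C8 bond.

**Step 13**
Reactants: 16
Product: 17 primary alcohol (C3–OH)
Conditions: TBAF, THF, 0 °C → rt
Reagents that add atoms: none
Why: Fluoride cleavage of the TBS ether; the MOM ether and alkyne are untouched.

**Step 14**
Reactants: 17
Product: 18 aldehyde (C3–CHO)
Conditions: Dess–Martin periodinane, NaHCO3, CH2Cl2, 0 °C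
Reagents that add atoms: none
Why: Mild oxidation of the primary alcohol that tolerates the electron-rich arene and the alkenes.

**Step 15**
Reactants: 18
Product: 19 alkynoic acid (C3–COOH)
Conditions: NaClO2, NaH2PO4, 2-methyl-2-butene, t-BuOH/H2O, rt
Reagents that add atoms: sodium chlorite (O=Cl[O-].[Na+]), which supplies the acid oxygen
Why: Pinnick oxidation, with the alkene scavenger protecting the isopropenyl group and the arene.

**Step 16**
Reactants: 19
Product: 20 exocyclic enol δ-lactone (6-methylene-tetrahydropyran-2-one; C9=C11H2), MOM aryl ether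
Conditions: Ag2CO3 (10 mol %), toluene, 60 °C
Reagents that add atoms: none
Why: Ag(I)-catalysed 6-exo-dig carboxylic acid cycloisomerization, promoted by the gem-disubstituted quaternary C10 (Thorpe–Ingold effect). It gives the dienophile with C10 configuration retained.

**Step 17**
Reactants: 20
Product: 21 phenol 2-alkyl-3,6-dimethoxyphenol bearing the enol lactone
Conditions: TESOTf, 2,2'-bipyridyl, CH2Cl2/MeCN, 0 °C → rt; then H2O
Reagents that add atoms: none
Why: Non-acidic, non-nucleophilic MOM removal spares the acyl-transfer-prone enol lactone and the isopropenyl group.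

**Step 18**
Reactants: 21
Product: 22 bicyclo[2.2.2]octenone IMDA adduct (C15 ketone, C16 dimethyl ketal, C14 methyl enol ether, C9–O lactone, ring B)
Conditions: PhI(OAc)2 (1.1 equiv), MeOH (5 equiv), solid NaHCO3, CH2Cl2 (0.01 M), 0 °C → rt (masked o-benzoquinone formation), then 50 °C, 12 h (IMDA)
Reagents that add atoms: methanol (CO)
Why: **Proposed new method:** PIDA oxidizes the phenol to a phenoxenium ion, which MeOH traps at C16 to give a 6,6-dimethoxy-3-methoxy-cyclohexa-2,4-dienone (masked o-benzoquinone). This push–pull diene is polarity-matched to the exocyclic enol lactone: C8, as the enol-ether β-carbon, is nucleophilic and bonds to the acyloxy-stabilised C9, while the δ-electrophilic C12 bonds to the nucleophilic enol-ester CH2 (C11). The four-atom tether (C7–C6–C5–C10) enforces fused-mode [4+2], forming C8–C9 and C11–C12 in one event. The lactone-ring face syn to C5 is attacked (cis-fused lactone, sets C9), a chair-like ring-B closure with equatorial isopropenyl sets C8/C12, and the bulky C10 prefers the endo position syn to C13=C14, away from the C16 ketal. The closest known reactions are the oxidative dearomatization/IMDA of masked o-benzoquinones with tethered unactivated alkenes and Diels–Alder reactions of enol ethers or ketene acetals with quinone monoketals. Using an exocyclic enol lactone as the 2π partner, to create an O-substituted quaternary carbon next to two other quaternary carbons, is unprecedented.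

**Step 19**
Reactants: 22
Product: 23 C14 ketone (C13H2)
Conditions: 1 M aq. HCl, THF, rt, 2 h
Reagents that add atoms: water (O)
Why: Enol-ether hydrolysis is fast, while the α-keto dimethyl ketal, lactone and isopropenyl group survive mild acid.

**Step 20**
Reactants: 23
Product: 24 C14 alcohol, OH syn to the C15/C16 bridge
Conditions: Al(O-i-Pr)3, i-PrOH/toluene, 80 °C, 24 h (acetone distilled off)
Reagents that add atoms: none
Why: Meerwein–Ponndorf–Verley reduction is reversible and funnels to the thermodynamic C14 alcohol, whose OH is on the open face away from C10; kinetic hydride delivery would give the 14-epimer. The doubly neopentyl C15 ketone is too hindered to react.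

**Step 21**
Reactants: 24
Product: 25 C14 acetate
Conditions: Ac2O, DMAP, pyridine, 50 °C
Reagents that add atoms: acetic anhydride (CC(=O)OC(C)=O)
Why: Acylation proceeds with retention at C14 to give the 14-OAc of the target.

**Step 22**
Reactants: 25
Product: 26 C15/C16 α-dione
Conditions: TFA/H2O (9:1), CH2Cl2, 0 °C → rt
Reagents that add atoms: water (O)
Why: Acid hydrolysis of the α-keto dimethyl ketal; the C14 acetate and lactone are retained.

**Step 23**
Reactants: 26
Product: 27 crotobarin
Conditions: Ph3P=CH2 (from Ph3PCH3Br, KOt-Bu), THF, 0 °C (1 equiv)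
Reagents that add atoms: methylenetriphenylphosphorane (C=P(c1ccccc1)(c1ccccc1)c1ccccc1)
Why: Wittig methylenation occurs chemoselectively at the less hindered, more electrophilic C16 ketone (C15 is flanked by quaternary C8); the lactone and acetate do not react. This gives the α-methylene ketone.

## Compound list
1 | 2,5-dimethoxyphenol | Oc1c(OC)ccc(OC)c1 | starting material
2 | 1-(methoxymethoxy)-2,5-dimethoxybenzene | COCOc1c(OC)ccc(OC)c1 | intermediate
3 | 2-bromo-1,4-dimethoxy-3-(methoxymethoxy)benzene | COCOc1c(OC)ccc(OC)c1Br | intermediate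
4 | cyclohex-2-en-1-one | O=C1C=CCCC1 | starting material
5 | prop-1-en-2-ylboronic acid | CC(=C)B(O)O | starting material
6 | (R)-3-isopropenylcyclohexanone | CC(=C)[C@@H]1CCCC(=O)C1 | intermediate
7 | TMS enol ether of 6 (C1–C6 enol) | CC(=C)[C@@H]1CCC=C(O[Si](C)(C)C)C1 | intermediate
8 | (R)-5-isopropenylcyclohex-2-en-1-one | CC(=C)[C@@H]1CC=CC(=O)C1 | intermediate
9 | (5R,6S)-6-methyl-5-isopropenylcyclohex-2-en-1-one | C[C@@H]1C(=O)C=CC[C@H]1C(C)=C | intermediate
10 | tert-butyl(3-iodopropoxy)dimethylsilane | CC(C)(C)[Si](C)(C)OCCCI | starting material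
11 | (5S,6S)-6-methyl-6-(3-TBSO-propyl)-5-isopropenylcyclohex-2-en-1-one | C[C@@]1(CCCO[Si](C)(C)C(C)(C)C)C(=O)C=CC[C@H]1C(C)=C | intermediate
12 | 2,3-epoxy ketone of 11 (epoxide stereo undefined) | C[C@@]1(CCCO[Si](C)(C)C(C)(C)C)C(=O)C2OC2C[C@H]1C(C)=C | intermediate
13 | alkynyl aldehyde | O=CC[C@@H](C(C)=C)[C@](C)(CCCO[Si](C)(C)C(C)(C)C)C#C | intermediate
14 | alkynyl alcohol (C7–OH) | OCC[C@@H](C(C)=C)[C@](C)(CCCO[Si](C)(C)C(C)(C)C)C#C | intermediate
15 | alkyl iodide (C7–I) | ICC[C@@H](C(C)=C)[C@](C)(CCCO[Si](C)(C)C(C)(C)C)C#C | intermediate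
16 | aryl-tethered TBS alkyne | COCOc1c(OC)ccc(OC)c1CC[C@@H](C(C)=C)[C@](C)(CCCO[Si](C)(C)C(C)(C)C)C#C | intermediate
17 | alcohol (C3–OH) | COCOc1c(OC)ccc(OC)c1CC[C@@H](C(C)=C)[C@](C)(CCCO)C#C | intermediate
18 | aldehyde (C3–CHO) | COCOc1c(OC)ccc(OC)c1CC[C@@H](C(C)=C)[C@](C)(CCC=O)C#C | intermediate
19 | alkynoic acid | COCOc1c(OC)ccc(OC)c1CC[C@@H](C(C)=C)[C@](C)(CCC(=O)O)C#C | intermediate
20 | enol lactone, MOM aryl ether | COCOc1c(OC)ccc(OC)c1CC[C@@H](C(C)=C)[C@]2(C)CCC(=O)OC2=C | intermediate
21 | phenol enol lactone | Oc1c(OC)ccc(OC)c1CC[C@@H](C(C)=C)[C@]2(C)CCC(=O)OC2=C | intermediate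
22 | IMDA adduct (C14 enol ether, C16 ketal, C15 ketone) | COC1(OC)C(=O)[C@]23CC[C@@H](C(=C)C)[C@]4(C)CCC(=O)O[C@@]42C[C@H]1C=C3OC | intermediate
23 | C14 ketone | COC1(OC)C(=O)[C@]23CC[C@@H](C(=C)C)[C@]4(C)CCC(=O)O[C@@]42C[C@H]1CC3=O | intermediate
24 | C14 alcohol | COC1(OC)C(=O)[C@]23CC[C@@H](C(=C)C)[C@]4(C)CCC(=O)O[C@@]42C[C@H]1C[C@@H]3O | intermediate
25 | C14 acetate ketal | COC1(OC)C(=O)[C@]23CC[C@@H](C(=C)C)[C@]4(C)CCC(=O)O[C@@]42C[C@H]1C[C@@H]3OC(C)=O | intermediate
26 | α-dione acetate | O=C1C(=O)[C@]23CC[C@@H](C(=C)C)[C@]4(C)CCC(=O)O[C@@]42C[C@H]1C[C@@H]3OC(C)=O | intermediate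
27 | crotobarin | C=C1C(=O)[C@]23CC[C@@H](C(=C)C)[C@]4(C)CCC(=O)O[C@@]42C[C@H]1C[C@@H]3OC(C)=O | target

**Total step count:** 23 (including the 2-step arene branch).

**Longest linear sequence:** 21 steps (steps 3–23, from cyclohexenone 4).

**Three steps most likely to fail**
1. **Step 18 (new IMDA).** Risks are competing [4+2] with the isopropenyl alkene, exo rather than endo orientation of C10, and dimerization of the masked o-benzoquinone. Fallback with known chemistry: use a tethered α-methylene cyclopentanone (C3 ketone, C9=CH2, C10 quaternary) as the ordinary electron-poor dienophile, run the masked o-benzoquinone IMDA, then Baeyer–Villiger oxidation. The tertiary C9 migrates with retention to give the same cis-fused δ-lactone.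
2. **Step 20 (C14 stereochemistry by equilibrating MPV).** The C14 ketone may not equilibrate, or retro-Claisen may compete. Fallback: NaBH4 reduction to the kinetic 14-epimer (hydride delivered from the open top face, OH on the C9/C10 side), then Mitsunobu inversion with p-nitrobenzoic acid, solvolysis, and acetylation.
3. **Step 12 (Negishi with the hindered di-ortho aryl bromide and a free terminal alkyne).** Fallback: add the aryllithium from 2 (2.2 equiv, because the alkyne is acidic) to aldehyde 13 to give the benzylic alcohol. Then deoxygenate by Barton–McCombie, or by Et3SiH/BF3 ionic reduction, and continue from the C3 alcohol with TBS removal and oxidation as in steps 13–15.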